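**Retrosynthetic overview**

1. Last disconnection: the two aryl O–CH3 bonds. The target comes from (2R)-5,8-dimethoxy-2-pentadecylchroman-4-one by BBr3 demethylation.
2. Key disconnection: ring B (the dihydropyranone) is cut at C3–C4 and at O1–C2, giving 2-hydroxy-3,6-dimethoxybenzaldehyde and heptadec-1-yne. Forward, this is a one-pot, redox-neutral formal [4+2] annulation: rhodium-catalysed alkyne hydroacylation (C3–C4), then squaramide-catalysed enantioselective 6-endo oxa-Michael closure (O1–C2, sets C2).
3. Enabling feature: the salicyloyl array on ring A, with phenolic O1 on C8a ortho to the C4 carbonyl carbon on C4a. O1 first chelates rhodium so that the formyl C–H bond is activated without decarbonylation, then acts as the nucleophile that closes ring B; the C5 oxygen is capped as a methyl ether so that O1 is the only phenol able to close.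
4. Fragments: the aldehyde from 2,5-dimethoxybenzaldehyde (Dakin oxidation, magnesium-mediated ortho-formylation); the alkyne from 1-bromopentadecane and lithium acetylide.
5. Ring order: ring A (arene) is bought; ring B is the only ring formed, in the key step.

Key step: step 4

Remark: chroman-4-one numbering is used (O1, C2, C3, C4 carbonyl, C4a, C5 to C8, C8a); the stereocentre of the target SMILES is read as 2R (priorities O1 > C3 > pentadecyl > H).

**Route**

Step 1
Reactants: 1 2,5-dimethoxybenzaldehyde
Product: 3 2,5-dimethoxyphenol, via 2,5-dimethoxyphenyl formate 2 (not isolated)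
Conditions: mCPBA (1.3 equiv), CH2Cl2, 0 °C to rt; aq. NaHCO3 wash; then K2CO3 (cat.), MeOH, rt
Reagents that add atoms: mCPBA (3-chloroperoxybenzoic acid), OOC(=O)c1cccc(Cl)c1
Why: Dakin-type Baeyer–Villiger oxidation, in which the electron-rich aryl group migrates to oxygen to give formate 2, which base-catalysed methanolysis cleaves to the phenol.

Step 2
Reactants: 3 2,5-dimethoxyphenol
Product: 5 2-hydroxy-3,6-dimethoxybenzaldehyde, via 2-(hydroxymethyl)-3,6-dimethoxyphenol 4 (not isolated)
Conditions: MgCl2 (2 equiv), Et3N (4 equiv), (CH2O)n (6 equiv), MeCN, reflux; aq. HCl work-up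
Reagents that add atoms: paraformaldehyde (reacts as formaldehyde), C=O
Why: Casnati–Skattebøl magnesium-mediated ortho-formylation, in which the magnesium phenoxide delivers formaldehyde to C6, the only free ortho position, and the magnesium salt of benzylic alcohol 4 is oxidised by a second formaldehyde through Oppenauer-type hydride transfer.

Step 3
Reactants: 6 1-bromopentadecane
Product: 7 heptadec-1-yne
Conditions: LiC≡CH·H2NCH2CH2NH2 (1.5 equiv), DMSO, 10 °C to rt
Reagents that add atoms: lithium acetylide ethylenediamine complex, [Li]C#C.NCCN
Why: SN2 alkylation of lithium acetylide by an unhindered primary bromide in DMSO, the standard entry to terminal alkynes.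

Step 4
Reactants: 5 2-hydroxy-3,6-dimethoxybenzaldehyde; 7 heptadec-1-yne
Product: 9 (2R)-5,8-dimethoxy-2-pentadecylchroman-4-one, via (E)-1-(2-hydroxy-3,6-dimethoxyphenyl)octadec-2-en-1-one 8 (not isolated)
Conditions: [RhCl(C8H12)]2 (2.5 mol %), dppf [Fe(C5H4PPh2)2] (5 mol %), Na2CO3 (5 mol %), PhMe, 80 °C until 5 is consumed; then −20 to 0 °C, quinine- or quinidine-derived bifunctional squaramide (3-{[3,5-bis(trifluoromethyl)phenyl]amino}-4-[(6'-methoxycinchonan-9-yl)amino]cyclobut-3-ene-1,2-dione of the 9-epi series, 10 mol %, pseudo-enantiomer as required for the 2R product); filtration through silica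
Reagents that add atoms: none
Why: Proposed new method: the rhodium phenoxide of 5 (monovalent rhodium) adds oxidatively into the formyl C–H bond to give a five-membered O,C-chelated acyl hydride of trivalent rhodium, syn-hydrometalation of 7 places rhodium on the unsubstituted alkyne carbon and C–C reductive elimination forms the C3–C4 bond of (E)-enone 8; in the cold second stage the quinuclidine nitrogen of the squaramide catalyst activates the phenolic O–H while its two N–H bonds bind the C4 carbonyl, and O1 adds to the enone β-carbon to form the O1–C2 bond, all atoms of 5 and 7 ending in 9 with no co-product. The closest known reaction types are the rhodium-catalysed hydroacylation of alkynes with salicylaldehydes, its tandem extension by base-promoted oxa-Michael closure to racemic or trans-2,3-disubstituted chroman-4-ones, and the cinchona-thiourea-catalysed enantioselective oxa-Michael cyclisation of activated 2'-hydroxyaryl alkylidene β-ketoesters; what has not been shown is the enantioselective closure of an unactivated β-alkyl enone that is generated in the same flask. Ring B closes in a 6-endo-trig oxa-Michael mode, the overall change being a formal [4+2] union of the O1–C8a–C4a–C4 unit with the two alkyne carbons. The only new stereocentre, C2, is controlled by the chiral catalyst, which holds the enone and the phenol in a hydrogen-bonded array and lets O1 reach only one face of the β-carbon (the pseudo-enantiomer of the catalyst that delivers 2R is fixed in a first analytical run). The step needs linear regioselectivity in the hydroacylation, for which the unhindered CH terminus of the 1-alkyne and the wide-bite-angle dppf ligand are relied on, freedom from decarbonylation, which the O1 chelate secures, a single site of closure, which the methyl ether on the C5 oxygen secures, and a slow uncatalysed (racemic) closure, for which the internal O–H···O=C hydrogen bond of 8 in toluene, the catalytic and insoluble Na2CO3 and the low temperature of the second stage are relied on.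

Step 5
Reactants: 9 (2R)-5,8-dimethoxy-2-pentadecylchroman-4-one
Product: 10 (2R)-5,8-dihydroxy-2-pentadecylchroman-4-one
Conditions: BBr3 (6 equiv), CH2Cl2, −78 °C to 0 °C, argon; then ice and degassed H2O, extraction under argon
Reagents that add atoms: none
Why: Lewis-acid ether cleavage (O–B coordination, then SN2 demethylation by bromide), in which the methyl C–O bonds react far faster than the secondary O1–C2 bond of the deactivated vinylogous-ester oxygen, and the base-free medium gives C2 no retro-oxa-Michael pathway.

**Compound list**

1 | 2,5-dimethoxybenzaldehyde | COc1ccc(OC)c(C=O)c1 | starting material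
2 | 2,5-dimethoxyphenyl formate | COc1ccc(OC)c(OC=O)c1 | intermediate
3 | 2,5-dimethoxyphenol | COc1ccc(OC)c(O)c1 | intermediate
4 | 2-(hydroxymethyl)-3,6-dimethoxyphenol (present as its magnesium salt) | OCc1c(O)c(OC)ccc1OC | intermediate
5 | 2-hydroxy-3,6-dimethoxybenzaldehyde | O=Cc1c(O)c(OC)ccc1OC | intermediate
6 | 1-bromopentadecane | CCCCCCCCCCCCCCCBr | starting material
7 | heptadec-1-yne | CCCCCCCCCCCCCCCC#C | intermediate
8 | (E)-1-(2-hydroxy-3,6-dimethoxyphenyl)octadec-2-en-1-one | CCCCCCCCCCCCCCC/C=C/C(=O)c1c(O)c(OC)ccc1OC | intermediate
9 | (2R)-5,8-dimethoxy-2-pentadecylchroman-4-one | CCCCCCCCCCCCCCC[C@@H]1CC(=O)c2c(OC)ccc(OC)c2O1 | intermediate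
10 | (2R)-5,8-dihydroxy-2-pentadecylchroman-4-one | CCCCCCCCCCCCCCC[C@@H]1CC(=O)c2c(O)ccc(O)c2O1 | target

**Step count and risks**

Total step count: 5. Longest linear sequence: 4 (steps 1, 2, 4, 5); step 3 is a one-step side branch.

Steps most likely to fail:

1. Step 4 (proposed new method). What may go wrong: hydrometalation of the alkyne with the reverse regiochemistry; base-mediated ring closure already during the hot hydroacylation stage, which would erode enantiopurity; and insufficient facial discrimination or retro-oxa-Michael equilibration in the cold stage. The fallback uses known chemistry, sets out from 5 and returns at 9. Hexadecanoyl chloride is treated with dimethylsulfoxonium methylide (Me3S(O)I, KOtBu, THF, reflux, then 0 °C) to give the sulfoxonium ylide 1-[dimethyl(oxo)-λ6-sulfanylidene]heptadecan-2-one F1. Compounds 5 and F1 are annulated with [RhCl2(C5Me5)]2 and AgSbF6 (DCE, 100 °C); this proceeds by phenol-directed formyl C–H activation at trivalent rhodium, carbene insertion and cyclodehydration of the resulting 1,3-diketone, and should give 5,8-dimethoxy-2-pentadecyl-4H-chromen-4-one F2. Copper hydride asymmetric conjugate reduction of F2 (Cu(OAc)2, DTBM-SEGPHOS, (EtO)2MeSiH, t-BuOH, toluene, rt), with the ligand enantiomer chosen so that hydride adds to the C2 face that gives 2R, should return 9.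

2. Step 2. What may go wrong: slow formylation at an ortho position flanked by a methoxy group, and condensation of the hydroxymethyl intermediate with a second phenol molecule at its free para position. The fallback sets out from 3 and returns at 5. Compound 3 is O-methoxymethylated (MOMCl, i-Pr2NEt, CH2Cl2) to 1,4-dimethoxy-2-(methoxymethoxy)benzene F3. Directed ortho-lithiation at the position between the OMOM and OMe groups (n-BuLi, TMEDA, THF, 0 °C) and a DMF quench should give 3,6-dimethoxy-2-(methoxymethoxy)benzaldehyde F4. Acetal cleavage (HCl, MeOH, rt) should return 5.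

3. Step 5. What may go wrong: Lewis-acid-mediated opening of ring B at O1–C2 or enolisation-driven loss of configuration at C2, incomplete cleavage of the C8 ether, and air oxidation of the hydroquinone during work-up. The fallback sets out from 9 and returns at 10. Oxidative demethylation with (NH4)2Ce(NO3)6 (MeCN/H2O, 0 °C) should give the quinone (2R)-2-pentadecyl-2,3-dihydro-4H-chromene-4,5,8-trione F5. Immediate reduction with Na2S2O4 (EtOAc/H2O, rt, argon) should give 10 without any Lewis acid or base touching C2.

**Further compounds**

F1 | step 4 | 1-[dimethyl(oxo)-λ6-sulfanylidene]heptadecan-2-one | CCCCCCCCCCCCCCCC(=O)C=S(C)(C)=O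
F2 | step 4 | 5,8-dimethoxy-2-pentadecyl-4H-chromen-4-one | CCCCCCCCCCCCCCCC1=CC(=O)c2c(OC)ccc(OC)c2O1
F3 | step 2 | 1,4-dimethoxy-2-(methoxymethoxy)benzene | COCOc1cc(OC)ccc1OC
F4 | step 2 | 3,6-dimethoxy-2-(methoxymethoxy)benzaldehyde | COCOc1c(C=O)c(OC)ccc1OC
F5 | step 5 | (2R)-2-pentadecyl-2,3-dihydro-4H-chromene-4,5,8-trione | CCCCCCCCCCCCCCC[C@@H]1CC(=O)C2=C(O1)C(=O)C=CC2=O
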